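The earlier runs and the new flask come from a simulation from invented constants, and the scatter is random.

If a larger charge of Z leaves a smaller fraction of it as L, you first want to know how steeply that fraction falls.

| flask | Z | remark | time |
|---|---|---|---|
| dusk | 0.75 M | run made earlier |  |
| spring | 3 M | run made earlier |  |
| flask | 1.5 M |  | 8.0 h |

- dusk (time / h: E / %, L / %, Z / %): 1.00: 0, 18, 43; 2.00: 0, 24, 27; 3.00: 2, 28, 17; 4.00: 1, 26, 17; 5.00: 0, 31, 12; 6.00: 0, 26, 11
- spring (time / h: E / %, L / %, Z / %): 1.00: 3, 14, 21; 2.00: 2, 14, 10; 3.00: 0, 15, 9; 4.00: 1, 13, 5; 5.00: 0, 14, 4; 6.00: 1, 14, 5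

(each reading ± 1.5 percentage points)

- share of E in E plus L at 4.0 min
- share of E in E plus L at 8.0 h
- which of E and L there is more of at 8.0 h

Read the two tables column against column, with every amount as a fraction of the charge. At 1.00 h, the missing part of the balance per part of L is 2.17 in the dusk run and 4.43 in the spring run, so it is larger at the larger charge. Now read down the L columns. From 3.00 h on, the L readings average 27.8% in the dusk run and 14.0% in the spring run.

The ln of the ratio of these plateaus, over the ln of the ratio of the charges, gives 0.494. This is what you carry: the plateau exponent, the downward slope of the ln of the plateau fraction against the ln of the charge, as read from the scattered readings of these two runs.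

Scaling from the dusk plateau, I reckon L in the flask at 19.7%. The E readings are of the size of the scatter of 1.5 percentage points, and over both runs together they average 0.833%. My share of E at 8.0 h is therefore 4.06%, with L ahead. I keep that weak figure for 4.0 min too, since no reading stands near that time.

The forecast gives 12% at 4.0 min and 3% at 8.0 h, with L ahead, and says of E that “the data hardly establish this”.

The flask gives 1.84% at 4.0 min and 3.42% at 8.0 h, with L ahead, 19.8% against 0.701% of E.

    Z ⇌ E (K = 4.56, k = 0.00537 /h)
    L → G (k = 8.95 × 10⁻⁵ /h)
    Z ⇌ J (K = 2.99, k = 0.0247 /h)
    Z ⇌ L (K = 2.40, k = 0.288 /h)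
    2 Z → Q (k = 0.536 /M/h)

In this flask, the passing of Z into L by its forward rate alone has a half-life of 2.4 h, while the first half-life of Z by 2 Z into Q alone is 0.622 h, which is shorter. At 8.00 h the flask holds 70.0% as Q, counted by the Z it holds, and 19.8% as L, where the plateau exponent gave 19.7%. For a neighbour charged with 0.60 M of Z, the same exponent gives 31.0%, and that flask holds 31.5% of L at 8.00 h.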